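Slowness in this flask I look for in two places: in the crossing of gas to coupling partner, which takes no notice of the substrate, or in the step of substrate with second chain carrier, which at a given c second chain carrier slows as c substrate falls.

- blue: substrate 0.075 M; gas 3 mM (held); initiator 0.25 mM; run made earlier
- flask: substrate 0.050 M; gas 3.0 mM (held); initiator 0.25 mM; time 40 h

blue run (percent of the substrate charged)

| time / h | substrate / % | product / % |
|---|---|---|
| 1.33 | 95.2 | 4.7 |
| 2.50 | 91.1 | 8.6 |
| 4.00 | 85.0 | 14.4 |
| 5.00 | 81.8 | 18.1 |
| 6.00 | 78.0 | 22.2 |
| 8.00 | 70.9 | 29.5 |

(each reading ± 0.3 percentage points)

- in percentages every species weighs as the substrate in it: one ended chains A counts as two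
- at the start none of coupling partner is dissolved
- what was read earlier has a scatter of 0.3 percentage points, one standard deviation
- steps under discussion: gas <-> coupling partner; 2 first chain carrier -> ended chains A; substrate + initiating radical -> capped initiator + first chain carrier; coupling partner + first chain carrier -> product + second chain carrier; coupling partner <-> dormant form; initiator -> 2 initiating radical; substrate + second chain carrier -> by-product + first chain carrier; 2 second chain carrier -> ended chains B
- the reaction counts as stopped when no species that holds the substrate changes by six tenths of a point or more over the second half of the time

1. at 40 h, what has stopped the reaction, if anything has (it is still moving / forward and back rates have come level / all of the substrate has reacted)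
2. part of the substrate gone at 40 h
3. the product standing at 40 h, as a percentage of the substrate charged

Take the crossing first, by itself. The blue run loses substrate along a line of 2.73 mM/h, and at that pace your flask's 0.050 M is through in 18.3 h, well inside 40 h, so this view gives total conversion.

Now add the substrate step. At the last blue reading, c substrate stood at 53.2 mM and the line still held, and from the two I read a first-order constant of 0.0514 /h there. Your flask starts lower than that level, so I let it decay pseudo-first-order from the start. Working in logarithms, I carry the decade time, the hours needed to lose one power of ten of the substrate at that constant: 44.8 h. In 40 h that makes 0.893 decades, so 12.8% stays and 87.2% is gone.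

Then the rest. In the blue run, product tracks lost substrate, 29.5% against 29.1%, a gap near the scatter of 0.3 percentage points, so in my reckoning the further steps leave the number as it is and I put product at 87.2% too. In that reckoning the substrate still falls by 23 points over the second half of the time, so I call the flask still moving.

The forecast differs: all of the substrate has reacted, 99.8% gone (95% to 100%) and 98.8% product (93% to 99.7%), on the ground that “the rate is zero order in substrate”.

At 40 h in the flask it is still moving, with 89.1% gone and 89.1% product. The slowness of the gas crossing makes practically no difference to this flask's conversion. The decade time of 44.8 h allowed 0.893 decades; the 11% of substrate left in the flask stands for 0.959 decades.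

    gas ⇌ coupling partner, rate k1*(csat - [coupling partner]) (kL = 0.991 /h)
    2 first chain carrier → ended chains A (k = 1.70 × 10⁶ /M/s)
    substrate + initiating radical → capped initiator + first chain carrier (k = 2.46 × 10⁶ /M/s)
    coupling partner + first chain carrier → product + second chain carrier (k = 4.87 × 10⁵ /M/s)
    coupling partner ⇌ dormant form (K = 41.2, k = 0.0452 /h)
    initiator → 2 initiating radical (k = 0.00554 /h)
    substrate + second chain carrier → by-product + first chain carrier (k = 28800 /M/s)
    2 second chain carrier → ended chains B (k = 1.20 × 10⁹ /M/s)

Read the same flask at 10 h: the decade time gives 0.223 decades, so 40.2% gone. The computed flask stands at 43.1%.

The earlier runs and the new flask are calculated on assumed constants; scatter was added.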